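**Plan**

1. Numbering: bicyclo[3.2.1]octane C1–C8 (C1 and C5 bridgeheads, C2/C4 ring carbonyl carbons, C3 acyl-bearing, C5 methyl-bearing, C6 CH2, C7 CH, C8 bridging C=O) plus cyclopentane carbons C9 (CMe2), C10 (CH–CMe2OH), C11 (CH2); ring A = C1,C2,C3,C4,C5,C8; ring B = C1,C8,C5,C6,C7; ring C = C1,C7,C9,C10,C11.
2. Retrosynthesis: after O–O reduction, the carbinol C–O bond, C9–C10 and C6–C7 are cut in one radical cascade back to the monocyclic ring A iodide 19. The enabling feature is that C6 is a CH2 on quaternary C5, held 1,3-syn across the C8 carbonyl to C7 of an alkenyl group on C1, while C9 lies five atoms from C10 of the prenyl group on C1.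
3. Iodide 19 is cut further at C3–acyl, C1–C11 (prenyl bromide) and C1–C7 (isobutyraldehyde), back to a symmetric 4,4-disubstituted 3,5-dimethoxycyclohexadienone made by Birch reductive methylation of methyl 2,6-dimethoxybenzoate.
4. Forward: ring A comes from the arene with C5 (CH3, CH2I) quaternary first; C1 is built by Mannich/Knoevenagel condensation and deconjugative prenylation; the acyl group is added last; ring B and then ring C close in step 11.
5. Stereochemistry: C5 becomes stereogenic (racemic) on mono-hydrolysis; C1 is set relative to C5 by prenylation anti to CH2I; the absolute configuration comes from resolution of 14 on a chiral phase; C7 and C10 are set in the cascade.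

Key step: step 11

Remark: β-dicarbonyl enols are drawn as one tautomer; racemates carry the prefix rac, and for 14 the SMILES shows the enantiomer that is carried on.

**Route**

Step 1
Reactants: 1 methyl 2,6-dimethoxybenzoate; 2 iodomethane
Product: 4 methyl 2,6-dimethoxy-1-methylcyclohexa-2,5-diene-1-carboxylate, via potassium ester dienolate 3 (not isolated)
Conditions: K, NH3(l), THF, t-BuOH (1 equiv), −78 °C; then MeI, −78 °C to rt
Reagents that add atoms: iodomethane (CI)
Why: Birch reductive alkylation: reduction of the o-methoxybenzoate with one protonation at the para carbon leaves the ester-stabilised 1,4-dihydro enolate, which is methylated at the ipso carbon to give the quaternary centre that becomes C5 (still achiral, the ring keeps a mirror plane).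

Step 2
Reactants: 4 methyl 2,6-dimethoxy-1-methylcyclohexa-2,5-diene-1-carboxylate
Product: 5 (2,6-dimethoxy-1-methylcyclohexa-2,5-dien-1-yl)methanol
Conditions: LiAlH4, THF, 0 °C; aq. NaOH work-up
Reagents that add atoms: none
Why: Hydride reduction of the ester with LiAlH4 gives the neopentyl alcohol whose carbon is C6, the enol ethers being inert to hydride and protected by the basic work-up.

Step 3
Reactants: 5 (2,6-dimethoxy-1-methylcyclohexa-2,5-dien-1-yl)methanol
Product: 6 6-(iodomethyl)-1,5-dimethoxy-6-methylcyclohexa-1,4-diene
Conditions: PPh3, I2, imidazole, toluene, 80 °C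
Reagents that add atoms: iodine (II)
Why: Garegg–Samuelsson (Appel-type) iodination, in which iodide displaces the alkoxyphosphonium group at the neopentyl carbon on heating while imidazole buffers the acid-labile enol ethers, whose nucleophilic carbon is remote from C6 so that participation or 1,2-vinyl shift is disfavoured.

Step 4
Reactants: 6 6-(iodomethyl)-1,5-dimethoxy-6-methylcyclohexa-1,4-diene
Product: 7 4-(iodomethyl)-3,5-dimethoxy-4-methylcyclohexa-2,5-dien-1-one
Conditions: t-BuOOH, (C5H5NH)2Cr2O7 (PDC, 20 mol %), Celite, PhH, rt
Reagents that add atoms: tert-butyl hydroperoxide (CC(C)(C)OO)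
Why: Chromium-mediated bis-allylic oxidation of the doubly activated ring CH2, the usual way to turn Birch alkylation products into 4,4-disubstituted cyclohexa-2,5-dienones, installs the C2 carbonyl, and a primary neopentyl iodide should be inert to these oxidants.

Step 5
Reactants: 7 4-(iodomethyl)-3,5-dimethoxy-4-methylcyclohexa-2,5-dien-1-one
Product: 8 rac-3-hydroxy-4-(iodomethyl)-5-methoxy-4-methylcyclohexa-2,5-dien-1-one
Conditions: NaOH (2 equiv), H2O/THF, 50 °C; then 1 M HCl to pH 3, 0 °C
Reagents that add atoms: sodium hydroxide ([Na+].[OH-])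
Why: Vinylogous ester saponification (addition–elimination of hydroxide at one of the two equivalent methoxy-bearing carbons) should stop after one methoxy group because the product is an unreactive vinylogous carboxylate; this desymmetrisation makes C5 a stereocentre, formed as the racemate.

Step 6
Reactants: 8 rac-3-hydroxy-4-(iodomethyl)-5-methoxy-4-methylcyclohexa-2,5-dien-1-one; 9 2-methylpropanal
Product: 12 rac-3-hydroxy-4-(iodomethyl)-5-methoxy-4-methyl-2-(2-methylprop-1-en-1-yl)cyclohexa-2,5-dien-1-one, via Mannich base 10 (not isolated), via isobutylidene dione 11 (not isolated)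
Conditions: i-PrCHO, piperidine (1.1 equiv), CH2Cl2, rt; then 1 M HCl, 0 °C
Reagents that add atoms: 2-methylpropanal (CC(C)C=O)
Why: Knoevenagel condensation run in two stages (Mannich addition at C1, the carbon between the carbonyl and the enol, then acid-induced loss of piperidine) followed by vinylogous tautomerisation of the isobutylidene dione to the conjugated dienol; the stoichiometric amine keeps the alkylidene from adding a second dione, and no new stereocentre is formed.

Step 7
Reactants: 12 rac-3-hydroxy-4-(iodomethyl)-5-methoxy-4-methyl-2-(2-methylprop-1-en-1-yl)cyclohexa-2,5-dien-1-one; 13 1-bromo-3-methylbut-2-ene (prenyl bromide)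
Product: 14 rac-(2R*,6S*)-6-(iodomethyl)-5-methoxy-6-methyl-2-(3-methylbut-2-en-1-yl)-2-(2-methylprop-1-en-1-yl)cyclohex-4-ene-1,3-dione
Conditions: LiOH (1.0 equiv), H2O/THF, 0 °C; then prenyl bromide, 0 °C to rt
Reagents that add atoms: 1-bromo-3-methylbut-2-ene (CC(C)=CCBr)
Why: Deconjugative α-alkylation of the Knoevenagel-derived dienolate (any residual 11 gives the same anion): prenyl bromide should attack C1 from the ring face opposite the iodomethyl group, the larger substituent on C5, so that the 2-methylprop-1-enyl group ends cis to CH2I, the aqueous lithium medium favouring C- over O-alkylation and the minor diastereomer being removed on silica.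

Step 8
Reactants: 14 rac-(2R*,6S*)-6-(iodomethyl)-5-methoxy-6-methyl-2-(3-methylbut-2-en-1-yl)-2-(2-methylprop-1-en-1-yl)cyclohex-4-ene-1,3-dione
Product: 15 (2R,6S)-6-(iodomethyl)-5-methoxy-6-methyl-2-(3-methylbut-2-en-1-yl)-2-(2-methylprop-1-en-1-yl)cyclohex-4-ene-1,3-dione
Conditions: preparative SFC, amylose tris(3,5-dimethylphenylcarbamate) stationary phase, CO2/i-PrOH
Reagents that add atoms: none
Why: Resolution of the racemate by chromatography on a chiral stationary phase, placed at this neutral, non-enolisable and configurationally inert stage; the iodine atom lets the absolute configuration of the collected enantiomer be assigned by anomalous X-ray dispersion.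

Step 9
Reactants: 15 (2R,6S)-6-(iodomethyl)-5-methoxy-6-methyl-2-(3-methylbut-2-en-1-yl)-2-(2-methylprop-1-en-1-yl)cyclohex-4-ene-1,3-dione
Product: 16 (2R,6S)-5-hydroxy-6-(iodomethyl)-6-methyl-2-(3-methylbut-2-en-1-yl)-2-(2-methylprop-1-en-1-yl)cyclohex-4-ene-1,3-dione
Conditions: LiI, pyridine, 100 °C; then cold 1 M HCl
Reagents that add atoms: none
Why: Nucleophilic O-demethylation of the vinylogous methyl ester by iodide (LiI dealkylation, SN2 at the methyl group with the dione enolate as leaving group) frees the C2/C4 dione without hydroxide or strong acid, so the non-enolisable C8 ketone, the alkenes and the neopentyl iodide (degenerate exchange only) should survive, with pyridine trapping the iodomethane.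

Step 10
Reactants: 16 (2R,6S)-5-hydroxy-6-(iodomethyl)-6-methyl-2-(3-methylbut-2-en-1-yl)-2-(2-methylprop-1-en-1-yl)cyclohex-4-ene-1,3-dione; 17 2-methylpropanoyl chloride
Product: 19 (4S,6R)-3-hydroxy-4-(iodomethyl)-4-methyl-6-(3-methylbut-2-en-1-yl)-2-(2-methylpropanoyl)-6-(2-methylprop-1-en-1-yl)cyclohex-2-ene-1,5-dione, via enol isobutyrate 18 (not isolated)
Conditions: i-PrCOCl, Et3N, CH2Cl2, 0 °C; then DMAP (20 mol %), rt; cold citric acid wash
Reagents that add atoms: 2-methylpropanoyl chloride (CC(C)C(Cl)=O)
Why: O-Acylation of the dione followed by DMAP-catalysed 1,3 O-to-C acyl transfer, the usual route to 2-acylcyclohexane-1,3-diones, should put the isobutyryl group on C3, the only enolisable carbon, and leaves both quaternary stereocentres untouched.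

Step 11
Reactants: 19 (4S,6R)-3-hydroxy-4-(iodomethyl)-4-methyl-6-(3-methylbut-2-en-1-yl)-2-(2-methylpropanoyl)-6-(2-methylprop-1-en-1-yl)cyclohex-2-ene-1,5-dione
Product: 20 (1S,3S,5S,7S)-3-(2-hydroperoxypropan-2-yl)-8-hydroxy-4,4,7-trimethyl-9-(2-methylpropanoyl)tricyclo[5.3.1.0(1,5)]undec-8-ene-10,11-dione (tertiary hydroperoxide of the target; C1 S, C5 S, C7 S, C10 S in the plan numbering)
Conditions: Bu3SnH (2.5 equiv) and dry air, each fed slowly, toluene (5 mM), 0 °C
Reagents that add atoms: dioxygen (O=O)
Why: Bu3Sn• abstracts iodine from C6; the primary C6 radical should add 5-exo-trig to C7 of the 2-methylprop-1-enyl group (ring B, bond C6–C7), the tertiary C9 radical then adds 5-exo-trig to C10 of the prenyl group (ring C, bond C9–C10), and the last tertiary radical is captured by O2, the peroxyl radical taking hydrogen from Bu3SnH to give the hydroperoxide and carry the chain. The closest known reaction type is the tin hydride/air reductive oxygenation of alkyl halides coupled to a tandem 5-exo radical cyclisation. C7 is controlled by geometry: C6 and C7 are cis on ring A and face each other across the C8 carbonyl, and only the C1–C7 rotamer with C9 exo (towards C8, away from the C2–C3–C4 bridge) lets the C9 radical reach C10 through a cis-fused five-membered ring, a radical closed the other way being unable to form ring C readily. C10 is controlled only by the face of the prenyl alkene that C9 attacks; the target needs the CMe2 terminus on the side of C6 and C8, a closure with little built-in bias, so the C10 epimer is expected alongside and is separated by chromatography here or after step 12. The step needs both ring closures to outrun the Dowd–Beckwith-type 1,2-acyl shift of the β-keto C6 radical (ring expansion through C8 or C4) and the capture of the C6 or C9 radical by O2 or tin hydride; the syn-1,3 pre-organisation on ring A should make the first closure much faster than the acyl shift, and 0 °C, high dilution and slow simultaneous feeding of Bu3SnH and air keep both traps scarce until the final tertiary radical is reached.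

Step 12
Reactants: 20 tertiary hydroperoxide of the target
Product: 21 (1S,3S,5S,7S)-8-hydroxy-3-(2-hydroxypropan-2-yl)-4,4,7-trimethyl-9-(2-methylpropanoyl)tricyclo[5.3.1.0(1,5)]undec-8-ene-10,11-dione (CNP0267234.1)
Conditions: PPh3, THF, 0 °C to rt
Reagents that add atoms: none
Why: Oxygen-atom transfer from the hydroperoxide to PPh3 reduces the O–O bond to the tertiary alcohol without affecting the ketones, the enol or any stereocentre.

**Compound list**

1 | methyl 2,6-dimethoxybenzoate | COC(=O)c1c(OC)cccc1OC | starting material
2 | iodomethane | CI | starting material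
3 | potassium enolate of methyl 2,6-dimethoxycyclohexa-2,5-diene-1-carboxylate (not isolated) | COC1=CCC=C(OC)C1=C([O-])OC.[K+] | intermediate
4 | methyl 2,6-dimethoxy-1-methylcyclohexa-2,5-diene-1-carboxylate | COC(=O)C1(C)C(OC)=CCC=C1OC | intermediate
5 | (2,6-dimethoxy-1-methylcyclohexa-2,5-dien-1-yl)methanol | OCC1(C)C(OC)=CCC=C1OC | intermediate
6 | 6-(iodomethyl)-1,5-dimethoxy-6-methylcyclohexa-1,4-diene | ICC1(C)C(OC)=CCC=C1OC | intermediate
7 | 4-(iodomethyl)-3,5-dimethoxy-4-methylcyclohexa-2,5-dien-1-one (achiral) | COC1=CC(=O)C=C(OC)C1(C)CI | intermediate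
8 | rac-3-hydroxy-4-(iodomethyl)-5-methoxy-4-methylcyclohexa-2,5-dien-1-one | COC1=CC(=O)C=C(O)C1(C)CI | intermediate
9 | 2-methylpropanal (isobutyraldehyde) | CC(C)C=O | starting material
10 | Mannich base, rac-3-hydroxy-4-(iodomethyl)-5-methoxy-4-methyl-2-[2-methyl-1-(piperidin-1-yl)propyl]cyclohexa-2,5-dien-1-one (diastereomer mixture, not isolated) | COC1=CC(=O)C(C(C(C)C)N2CCCCC2)=C(O)C1(C)CI | intermediate
11 | isobutylidene dione, rac-6-(iodomethyl)-5-methoxy-6-methyl-2-(2-methylpropylidene)cyclohex-4-ene-1,3-dione (alkene geometry not defined, not isolated) | COC1=CC(=O)C(=CC(C)C)C(=O)C1(C)CI | intermediate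
12 | rac-3-hydroxy-4-(iodomethyl)-5-methoxy-4-methyl-2-(2-methylprop-1-en-1-yl)cyclohexa-2,5-dien-1-one | COC1=CC(=O)C(C=C(C)C)=C(O)C1(C)CI | intermediate
13 | 1-bromo-3-methylbut-2-ene (prenyl bromide) | CC(C)=CCBr | starting material
14 | rac-(2R*,6S*)-6-(iodomethyl)-5-methoxy-6-methyl-2-(3-methylbut-2-en-1-yl)-2-(2-methylprop-1-en-1-yl)cyclohex-4-ene-1,3-dione (CH2I cis to the 2-methylprop-1-enyl group; one enantiomer drawn) | COC1=CC(=O)[C@@](CC=C(C)C)(C=C(C)C)C(=O)[C@@]1(C)CI | intermediate
15 | (2R,6S)-6-(iodomethyl)-5-methoxy-6-methyl-2-(3-methylbut-2-en-1-yl)-2-(2-methylprop-1-en-1-yl)cyclohex-4-ene-1,3-dione | COC1=CC(=O)[C@@](CC=C(C)C)(C=C(C)C)C(=O)[C@@]1(C)CI | intermediate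
16 | (2R,6S)-5-hydroxy-6-(iodomethyl)-6-methyl-2-(3-methylbut-2-en-1-yl)-2-(2-methylprop-1-en-1-yl)cyclohex-4-ene-1,3-dione | OC1=CC(=O)[C@@](CC=C(C)C)(C=C(C)C)C(=O)[C@@]1(C)CI | intermediate
17 | 2-methylpropanoyl chloride (isobutyryl chloride) | CC(C)C(Cl)=O | starting material
18 | enol isobutyrate of 16 (2-methylpropanoate on the C4 enol oxygen, configuration as in 16, not isolated) | CC(C)C(=O)OC1=CC(=O)[C@@](CC=C(C)C)(C=C(C)C)C(=O)[C@@]1(C)CI | intermediate
19 | (4S,6R)-3-hydroxy-4-(iodomethyl)-4-methyl-6-(3-methylbut-2-en-1-yl)-2-(2-methylpropanoyl)-6-(2-methylprop-1-en-1-yl)cyclohex-2-ene-1,5-dione (radical precursor; CH2I cis to the 2-methylprop-1-enyl group) | CC(C)C(=O)C1=C(O)[C@](C)(CI)C(=O)[C@](CC=C(C)C)(C=C(C)C)C1=O | intermediate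
20 | (1S,3S,5S,7S)-3-(2-hydroperoxypropan-2-yl)-8-hydroxy-4,4,7-trimethyl-9-(2-methylpropanoyl)tricyclo[5.3.1.0(1,5)]undec-8-ene-10,11-dione | CC(C)C(=O)C1=C(O)[C@]2(C)C[C@H]3C(C)(C)[C@@H](C(C)(C)OO)C[C@@]3(C1=O)C2=O | intermediate
21 | (1S,3S,5S,7S)-8-hydroxy-3-(2-hydroxypropan-2-yl)-4,4,7-trimethyl-9-(2-methylpropanoyl)tricyclo[5.3.1.0(1,5)]undec-8-ene-10,11-dione | CC(C)C(=O)C1=C(O)[C@]2(C)C[C@H]3C(C)(C)[C@@H](C(C)(C)O)C[C@@]3(C1=O)C2=O | target

**Step count and risks**

Total step count: 12. Longest linear sequence: 12 steps, from methyl 2,6-dimethoxybenzoate.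

Steps most likely to fail:

Step 11. What may go wrong: dioxygen or tin hydride captures the C6 or C9 radical before it has cyclised, the C6 radical undergoes the 1,2-acyl shift (ring expansion) instead of closing ring B, or the second closure shows poor facial selectivity at C10. The fallback separates ring formation from oxygenation. Setting out from 19, the same two 5-exo closures are run under argon as a cobalt-catalysed dehydrohalogenative (Heck-type) radical cyclisation [Co(dmgH)2(py)Cl (cat.), i-Pr2NEt, MeCN, blue light]. The last tertiary radical is taken up by cobalt and released by β-hydride loss as the isopropenyl tricycle F1. Mukaiyama hydration of its 1,1-disubstituted alkene [Co(acac)2 (cat.), PhSiH3, O2, i-PrOH; then PPh3] then adds the tertiary hydroxyl with Markovnikov orientation, and the sequence comes back to the route at 21.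

Step 7. What may go wrong: O-alkylation of the ambident dienolate, solvolysis of prenyl bromide, or poor facial selectivity at C1 because CH2I and CH3 differ too little. Setting out from 12, a Tsuji–Trost allylation [allyl methyl carbonate, Pd(PPh3)4 (cat., zerovalent palladium), THF, rt, dark] uses a soft and bulky π-allylpalladium electrophile. It is C-selective, should respond more strongly to the shielding by CH2I, and should give allyl dione F2. Cross-metathesis of its monosubstituted alkene with 2-methylbut-2-ene (second-generation Grubbs catalyst, (H2IMes)(PCy3)Cl2Ru=CHPh, CH2Cl2, 40 °C), to which the trisubstituted 2-methylprop-1-enyl group is inert, converts allyl into prenyl and comes back to the route at 14.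

Step 10. What may go wrong: once the acyl group is on C3 the triketone anion lies next to the neopentyl iodide and its acyl oxygen may close a six-membered ring onto C6 (intramolecular O-alkylation), or the O-to-C acyl transfer stalls at the hindered carbon. The fallback reverses the order so that the iodide is consumed before the acyl group arrives. Setting out from 16, the tin hydride/air cascade of step 11 is run on the dione itself to give des-acyl hydroperoxide F3, and PPh3 reduces it to des-acyl alcohol F4. The isobutyryl group is then introduced as in step 10 (i-PrCOCl, Et3N; then DMAP) through enol isobutyrate F5, which comes back to the route at 21.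

Further compounds
F1 | step 11 | isopropenyl tricycle, prop-1-en-2-yl on C10 in place of the carbinol, C1, C5, C7 and C10 as in 21 | CC(C)C(=O)C1=C(O)[C@]2(C)C[C@H]3C(C)(C)[C@@H](C(C)=C)C[C@@]3(C1=O)C2=O
F2 | step 7 | allyl dione, rac-(2R*,6S*)-6-(iodomethyl)-5-methoxy-6-methyl-2-(2-methylprop-1-en-1-yl)-2-(prop-2-en-1-yl)cyclohex-4-ene-1,3-dione | COC1=CC(=O)[C@@](CC=C)(C=C(C)C)C(=O)[C@@]1(C)CI
F3 | step 10 | des-acyl hydroperoxide, 20 with H in place of the isobutyryl group on C3 | C1=C(O)[C@]2(C)C[C@H]3C(C)(C)[C@@H](C(C)(C)OO)C[C@@]3(C1=O)C2=O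
F4 | step 10 | des-acyl alcohol, 21 with H in place of the isobutyryl group on C3 | C1=C(O)[C@]2(C)C[C@H]3C(C)(C)[C@@H](C(C)(C)O)C[C@@]3(C1=O)C2=O
F5 | step 10 | enol isobutyrate of F4 (2-methylpropanoate on the C4 enol oxygen) | C1=C(OC(=O)C(C)C)[C@]2(C)C[C@H]3C(C)(C)[C@@H](C(C)(C)O)C[C@@]3(C1=O)C2=O
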